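**Plan**

Ring B is labelled B1 (quaternary carbon with methyl and geranyl), B2 (C–OH), B3 (C–acetyl), B4 (C=O), B5 (C–CH2–aryl) and B6 (C–OH); ring A is the butanoyl geranyl phloroglucinol; geranyl = (2E)-3,7-dimethylocta-2,6-dien-1-yl.
Retrosynthesis cuts, in this order: the two C–C bonds of the CH2 bridge (B5–CH2 and CH2–ring A), the CH3–CO bond of the acetyl group (back to a thioester), the ring bond B3–B4, the two aldol bonds B2–B3 and B6–B5, and the two geranyl–carbon bonds (at B1 and on ring A).
The feature that allows the ring opening: B1 carries two arms, B2–B3 and B6–B5, that differ only in what B3 and B5 bear. With B3–B4 cut and B4 written as a second thioester, the chain has two identical β-keto thioester arms on B1, is achiral, and holds all six ring B carbons.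
Forward: the chain grows outward from a geranylated methylmalonate (B1 first, then both arms by twofold aldol addition and oxidation), ring B closes, the thioester becomes the acetyl group, and separately geranylated ring A is joined last through the one-carbon bridge.
Stereochemistry: the only stereocentre, B1, arises in the ring closure, where a chiral magnesium bis(oxazoline) complex decides which enantiotopic arm is the enolate and which the acyl donor. No later step touches this quaternary carbon, and both E alkenes come unchanged from geranyl bromide.

Key step: step 6

Assumption: ring B compounds are drawn in the enol tautomer of the target, and the ligand enantiomer for step 6 is the one that leads to the (R) product; the sense of induction is to be established in the first experiment.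

**Route**

Step 1
Reactants: 1 dimethyl methylmalonate; 2 geranyl bromide
Product: 3 dimethyl 2-geranyl-2-methylpropanedioate
Conditions: NaH (1.1 equiv), THF/DMF, 0 °C → rt
Reagents that add atoms: none
Why: Malonate alkylation, in which the sodium enolate of 1 displaces the primary allylic bromide by SN2 and so forms the quaternary carbon that becomes B1, with the E alkene of 2 untouched.

Step 2
Reactants: 3 dimethyl 2-geranyl-2-methylpropanedioate
Product: 4 2-geranyl-2-methylpropane-1,3-diol
Conditions: LiAlH4, THF, 0 °C → reflux; H2O/aq NaOH work-up
Reagents that add atoms: none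
Why: Hydride reduction of both ester groups of the disubstituted malonate should give the neopentyl 1,3-diol, and LiAlH4 leaves isolated trisubstituted alkenes alone.

Step 3
Reactants: 4 2-geranyl-2-methylpropane-1,3-diol
Product: 5 2-geranyl-2-methylpropanedial
Conditions: DMP (2.6 equiv), CH2Cl2, 0 °C → rt
Reagents that add atoms: none
Why: Dess–Martin oxidation takes both primary alcohols to aldehydes under neutral conditions; the dialdehyde has no α-hydrogen, so it cannot enolize, and the 1,3-relationship allows no lactol on the way.

Step 4
Reactants: 5 2-geranyl-2-methylpropanedial; 6 S-ethyl thioacetate (3 equiv)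
Product: 7 S,S-diethyl 4-geranyl-3,5-dihydroxy-4-methylheptanebis(thioate), mixture of diastereomers
Conditions: LiN(iPr)2 (3 equiv), THF, −78 °C; then 5, −78 °C; AcOH quench at −78 °C
Reagents that add atoms: none
Why: Twofold aldol addition of the lithium thioester enolate to the non-enolizable neopentyl aldehydes at low temperature attaches both two-carbon arms in one operation; the carbinol stereocentres are irrelevant because step 5 removes them.

Step 5
Reactants: 7 S,S-diethyl 4-geranyl-3,5-dihydroxy-4-methylheptanebis(thioate)
Product: 8 S,S-diethyl 4-geranyl-4-methyl-3,5-dioxoheptanebis(thioate), achiral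
Conditions: DMP (2.5 equiv), CH2Cl2, 0 °C → rt; quick filtration through neutral silica, used at once
Reagents that add atoms: none
Why: Dess–Martin oxidation of β-hydroxy thioesters to β-keto thioesters is routine and base-free, so all diastereomers of 7 should converge on achiral 8 without giving the chain a chance to cyclize before it meets the chiral complex.

Step 6
Reactants: 8 S,S-diethyl 4-geranyl-4-methyl-3,5-dioxoheptanebis(thioate)
Product: 9 S-ethyl (3R)-3-geranyl-2,4-dihydroxy-3-methyl-6-oxocyclohexa-1,4-diene-1-carbothioate
Conditions: Mg(OTf)2 (1.05 equiv), Ph-box [2,2'-(propane-2,2-diyl)bis(4-phenyl-4,5-dihydro-1,3-oxazole)] (1.15 equiv, enantiomer chosen for the configuration of 9), N-methylmorpholine (2.5 equiv), 4 Å MS, CH2Cl2, −20 °C → rt; cold 1 M HCl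
Reagents that add atoms: none
Why: Proposed new method: the divalent magnesium centre of the Mg(OTf)2/Ph-box complex binds one β-keto thioester arm of 8 as an O,O-chelate, which makes it acidic enough for N-methylmorpholine to enolize, while the other arm sits on the same metal as a neutral chelate with an activated thioester; the enolate carbon B3 adds to that thioester carbonyl B4, ethanethiol leaves, and the acyl trione is deprotonated at once, so the closure cannot reverse. The closest known reactions are magnesium salt/amine soft-enolization Claisen and Dieckmann condensations of thioesters, magnesium bis(oxazoline)/amine enolization of 1,3-dicarbonyl compounds in enantioselective conjugate additions, and catalytic desymmetrizing aldol cyclizations of prochiral 2,2-disubstituted 1,3-diketones. Ring B closes in a 6-exo-trig mode, allowed whether the delocalized enolate is counted as enolendo (B2=B3) or enolexo (B3=C(O)SEt). The configuration at B1 follows only from which enantiotopic arm is the nucleophile; the C2-symmetric ligand is meant to enforce this by tolerating, in the chair-like transition state, the small methyl group next to its phenyl substituent and the geranyl chain only in an open quadrant, and because the two chelates interconvert quickly the faster-closing one should set the product. The step needs carbon over oxygen acylation and no racemic background closure: the chelated magnesium enolate favours carbon attack (an enol lactone from oxygen attack would remain an acyl donor that can return), and the weak amine cannot enolize an unbound arm or form much thiolate, which also protects the non-enolizable 1,3-diketone from retro-Claisen cleavage.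

Step 7
Reactants: 9 S-ethyl (3R)-3-geranyl-2,4-dihydroxy-3-methyl-6-oxocyclohexa-1,4-diene-1-carbothioate
Product: 10 S-ethyl (3R)-3-geranyl-3-methyl-6-oxo-2,4-bis(trimethylsilyloxy)cyclohexa-1,4-diene-1-carbothioate
Conditions: BSA (2.5 equiv), CH2Cl2, rt; volatiles removed in vacuo, crude used directly
Reagents that add atoms: N,O-bis(trimethylsilyl)acetamide (BSA), CC(=N[Si](C)(C)C)O[Si](C)(C)C
Why: Neutral O-silylation of the two acidic enol hydroxyls masks the vinylogous acids, which would otherwise protonate the organozinc reagent and turn the thioester into an unreactive trionate; a regioisomeric bis(silyl enol ether) would serve equally, since all converge on hydrolysis.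

Step 8
Reactants: 10 S-ethyl (3R)-3-geranyl-3-methyl-6-oxo-2,4-bis(trimethylsilyloxy)cyclohexa-1,4-diene-1-carbothioate
Product: 12 (4R)-2-acetyl-4-geranyl-3,5-dihydroxy-4-methylcyclohexa-2,5-dien-1-one, via bis(trimethylsilyl) enol ether of the methyl ketone 11 (not isolated)
Conditions: MeZnI (3 equiv), PdCl2(PPh3)2 (10 mol %), toluene/THF, rt; then 1 M HCl, THF, 0 °C
Reagents that add atoms: methylzinc iodide, C[Zn]I
Why: Fukuyama coupling, in which zerovalent palladium inserts into the acyl–sulfur bond, methyl is transferred from zinc and reductive elimination gives the methyl ketone without touching ketone, enol ether or alkene; dilute acid then cleaves both silyl enol ethers, and the quaternary carbon is not involved.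

Step 9
Reactants: 13 1-(2,4,6-trihydroxyphenyl)butan-1-one (1.5 equiv); 2 geranyl bromide
Product: 14 1-(3-geranyl-2,4,6-trihydroxyphenyl)butan-1-one
Conditions: 10% aq KOH, 0 °C → rt; then 1 M HCl
Reagents that add atoms: none
Why: Electrophilic C-alkylation of the phloroglucinol phenoxide in water, where hydrogen bonding to oxygen favours attack through carbon; the two free ring positions are equivalent and a deficit of bromide limits double alkylation.

Step 10
Reactants: 12 (4R)-2-acetyl-4-geranyl-3,5-dihydroxy-4-methylcyclohexa-2,5-dien-1-one; 14 1-(3-geranyl-2,4,6-trihydroxyphenyl)butan-1-one (1.2 equiv)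
Product: 17 CNP0209203.1 (target), via ring B Mannich base 15 (not isolated), via exocyclic methylene trione 16 (not isolated)
Conditions: dimethyl(methylidene)ammonium iodide (1.05 equiv), MeCN, 0 °C → rt; then 14, NaOAc (1.5 equiv), 50 °C
Reagents that add atoms: dimethyl(methylidene)ammonium iodide, C=[N+](C)C.[I-]
Why: Mannich reaction at the only free enolic carbon B5 gives the betaine 15, which loses dimethylamine (E1cB) to the exocyclic enone 16; this is captured by the single free aromatic carbon of 14 in a Michael/Friedel–Crafts alkylation with rearomatization, under mild, weakly basic conditions that leave the quaternary stereocentre and the acetyl position unchanged.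

**Compound list**

1 | dimethyl methylmalonate (dimethyl 2-methylpropanedioate) | COC(=O)C(C)C(=O)OC | starting material
2 | geranyl bromide, (2E)-1-bromo-3,7-dimethylocta-2,6-diene | BrC/C=C(\C)CCC=C(C)C | starting material
3 | dimethyl 2-geranyl-2-methylpropanedioate | COC(=O)C(C)(C/C=C(\C)CCC=C(C)C)C(=O)OC | intermediate
4 | 2-geranyl-2-methylpropane-1,3-diol | OCC(C)(CO)C/C=C(\C)CCC=C(C)C | intermediate
5 | 2-geranyl-2-methylpropanedial | O=CC(C)(C=O)C/C=C(\C)CCC=C(C)C | intermediate
6 | S-ethyl thioacetate (S-ethyl ethanethioate) | CCSC(C)=O | starting material
7 | S,S-diethyl 4-geranyl-3,5-dihydroxy-4-methylheptanebis(thioate), mixture of diastereomers | CCSC(=O)CC(O)C(C)(C/C=C(\C)CCC=C(C)C)C(O)CC(=O)SCC | intermediate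
8 | S,S-diethyl 4-geranyl-4-methyl-3,5-dioxoheptanebis(thioate), achiral | CCSC(=O)CC(=O)C(C)(C/C=C(\C)CCC=C(C)C)C(=O)CC(=O)SCC | intermediate
9 | S-ethyl (3R)-3-geranyl-2,4-dihydroxy-3-methyl-6-oxocyclohexa-1,4-diene-1-carbothioate | CCSC(=O)C1=C(O)[C@](C)(C/C=C(\C)CCC=C(C)C)C(O)=CC1=O | intermediate
10 | S-ethyl (3R)-3-geranyl-3-methyl-6-oxo-2,4-bis(trimethylsilyloxy)cyclohexa-1,4-diene-1-carbothioate (one regioisomer drawn) | CCSC(=O)C1=C(O[Si](C)(C)C)[C@](C)(C/C=C(\C)CCC=C(C)C)C(O[Si](C)(C)C)=CC1=O | intermediate
11 | (4R)-2-acetyl-4-geranyl-4-methyl-3,5-bis(trimethylsilyloxy)cyclohexa-2,5-dien-1-one | CC(=O)C1=C(O[Si](C)(C)C)[C@](C)(C/C=C(\C)CCC=C(C)C)C(O[Si](C)(C)C)=CC1=O | intermediate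
12 | (4R)-2-acetyl-4-geranyl-3,5-dihydroxy-4-methylcyclohexa-2,5-dien-1-one | CC(=O)C1=C(O)[C@](C)(C/C=C(\C)CCC=C(C)C)C(O)=CC1=O | intermediate
13 | 1-(2,4,6-trihydroxyphenyl)butan-1-one | CCCC(=O)c1c(O)cc(O)cc1O | starting material
14 | 1-(3-geranyl-2,4,6-trihydroxyphenyl)butan-1-one | CCCC(=O)c1c(O)cc(O)c(C/C=C(\C)CCC=C(C)C)c1O | intermediate
15 | (4R)-2-acetyl-6-[(dimethylamino)methyl]-4-geranyl-3,5-dihydroxy-4-methylcyclohexa-2,5-dien-1-one | CC(=O)C1=C(O)[C@](C)(C/C=C(\C)CCC=C(C)C)C(O)=C(CN(C)C)C1=O | intermediate
16 | (4S)-2-acetyl-4-geranyl-3-hydroxy-4-methyl-6-methylidenecyclohex-2-ene-1,5-dione (same spatial arrangement as 12; the descriptor changes only through the CIP priorities) | CC(=O)C1=C(O)[C@](C)(C/C=C(\C)CCC=C(C)C)C(=O)C(=C)C1=O | intermediate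
17 | CNP0209203.1, (4R)-2-acetyl-6-[(3-butanoyl-5-geranyl-2,4,6-trihydroxyphenyl)methyl]-4-geranyl-3,5-dihydroxy-4-methylcyclohexa-2,5-dien-1-one | CCCC(=O)c1c(O)c(C/C=C(\C)CCC=C(C)C)c(O)c(CC2=C(O)[C@@](C)(C/C=C(\C)CCC=C(C)C)C(O)=C(C(C)=O)C2=O)c1O | target

**Step count and risks**

Total step count: 10. Longest linear sequence: 9 steps (steps 1–8 and 10, from dimethyl methylmalonate); step 9 is a one-step side branch.

Steps most likely to fail:

1. Step 6 (proposed new method). The chiral complex may discriminate poorly between the two enantiotopic arms, oxygen acylation may compete, or the strongly chelating product may slow the reaction and let an unselective closure take over. Fallback by known chemistry, setting out from 8: the chain is closed without a chiral ligand by ordinary soft-enolization Dieckmann condensation (MgBr2·OEt2, Et3N, CH2Cl2, rt) to the racemic S-ethyl thioester trione F1. This acidic racemate is then resolved by preparative chromatography on a chiral stationary phase, or by crystallization of its salt with a cinchona alkaloid. The (R) enantiomer is 9, where the route is rejoined; the (S)-enantiomer of 9 F2 is set aside.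

2. Step 8. Oxidative addition of zerovalent palladium into the hindered, electron-rich vinylogous thioester may be slow, or the silyl groups may be lost to zinc halide so that the freed acid protonates the zinc reagent. Fallback, setting out from 9 and skipping the silylation: a base-free Liebeskind–Srogl coupling of the free thioester with Me4Sn (Pd2(dba)3, tri(2-furyl)phosphine, CuO2PPh2 as the monovalent copper thiolate scavenger, THF, 50 °C). No basic organometallic is present, so the acidic enols need no protection. The methyl ketone is obtained directly and the route is rejoined at 12; no new compound is formed on the way.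

3. Step 10. The reactive enone 16 may be intercepted by unreacted 12 or by 15, giving a symmetric ring B dimer, or the bridge may exchange between rings on prolonged heating. Fallback with reversed roles, setting out from 14: aminomethylation of its last free ring carbon with dimethyl(methylidene)ammonium iodide in MeCN gives the ring A Mannich base F3, which has no free ring position left for self-coupling. Heating F3 with 12 and NaOAc in dioxane at 80 °C releases dimethylamine and forms the ring A ortho-quinone methide F4, which is trapped by the enol carbon B5 of 12 in a Michael addition. This gives the target directly, so the route is rejoined at 17.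

**Further compounds**

F1 | step 6 | racemic S-ethyl 3-geranyl-2,4-dihydroxy-3-methyl-6-oxocyclohexa-1,4-diene-1-carbothioate | CCSC(=O)C1=C(O)C(C)(C/C=C(\C)CCC=C(C)C)C(O)=CC1=O
F2 | step 6 | S-ethyl (3S)-3-geranyl-2,4-dihydroxy-3-methyl-6-oxocyclohexa-1,4-diene-1-carbothioate, the (S)-enantiomer of 9 | CCSC(=O)C1=C(O)[C@@](C)(C/C=C(\C)CCC=C(C)C)C(O)=CC1=O
F0 | step 8 | none | none
F3 | step 10 | 1-[3-[(dimethylamino)methyl]-5-geranyl-2,4,6-trihydroxyphenyl]butan-1-one | CCCC(=O)c1c(O)c(CN(C)C)c(O)c(C/C=C(\C)CCC=C(C)C)c1O
F4 | step 10 | ring A ortho-quinone methide, 2-butanoyl-4-geranyl-3,5-dihydroxy-6-methylidenecyclohexa-2,4-dien-1-one | CCCC(=O)C1=C(O)C(=C)C(=O)C(C/C=C(\C)CCC=C(C)C)=C1O
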